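**Retrosynthetic overview**
1. Target 37 comes from its octamethyl ether 36 (BBr3). 36 comes from carbinol 35 by Friedel–Crafts closure of the seven-membered ring (ring A carbon ortho to the furan oxygen attacks the benzylic cation).
2. 35 comes from deoxybenzoin 34 and β-keto ester 33. The key union is a crossed Claisen condensation of arylacetate 30 (both dihydrobenzofurans in place) with methyl 2,4-dimethoxybenzoate 31.
3. 30 comes from dihydrobenzofuran 2 (on ring B), made by enantioselective Rh-carbene C–H insertion of the diazo compound from diaryl ketone 23. Ketone 23 comes from the aryllithium of bromide 12 and phthalide 20.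
4. Bromide 12 (dihydrobenzofuran 1 on ring A) is made by the same ketone → hydrazone → diazo → C–H insertion → acid epimerisation sequence from aldehyde 1, alcohol 2 and bromide 5.
5. Ring order: dihydrofuran on ring A, then dihydrofuran on ring B, then the seven-membered carbocycle.

Abbreviations: G = (2S,3S)-3-(3,5-dimethoxyphenyl)-4-methoxy-2-(4-methoxyphenyl)-2,3-dihydro-1-benzofuran-6-yl (the unit of 12 joined through C6); PMB = 4-methoxybenzyl; TIPS = triisopropylsilyl; Rh2(PTAD)4 = dirhodium tetrakis[2-(1-adamantyl)-2-phthalimidoacetate].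

The enantiomer of Rh2(PTAD)4 that gives the (3S) centre, as checked on compound 11, is used in steps 6 and 15.

**Route**

Step 1
Reactants: 1 4-bromo-2,6-difluorobenzaldehyde; 2 4-methoxybenzyl alcohol
Product: 3 4-bromo-2-fluoro-6-(4-methoxybenzyloxy)benzaldehyde
Conditions: 2, NaH, THF, 0 °C; then 1, −20 → 23 °C
Reagents that add atoms: none
Why: SNAr of an aldehyde-activated ortho fluoride by the alkoxide; the first alkoxy group deactivates the ring, so substitution stops at the mono-ether.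

Step 2
Reactants: 3 4-bromo-2-fluoro-6-(4-methoxybenzyloxy)benzaldehyde
Product: 4 4-bromo-2-methoxy-6-(4-methoxybenzyloxy)benzaldehyde
Conditions: NaOMe (3 equiv), MeOH/THF, 65 °C
Reagents that add atoms: sodium methoxide, [Na+].[O-]C
Why: Second SNAr at the remaining ortho fluoride gives the differentiated 2,6-diether without any selective dealkylation; bromide is not displaced.

Step 3
Reactants: 4 4-bromo-2-methoxy-6-(4-methoxybenzyloxy)benzaldehyde; 5 1-bromo-3,5-dimethoxybenzene
Product: 7 rac-[4-bromo-2-methoxy-6-(4-methoxybenzyloxy)phenyl](3,5-dimethoxyphenyl)methanol, via aryl Grignard reagent 6 (not isolated)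
Conditions: 5, Mg, I2 (cat.), THF, reflux; then 4, 0 → 23 °C; then H2O
Reagents that add atoms: none
Why: Grignard addition to the aldehyde; the aryl bromide of 4 does not exchange with ArMgBr, and the racemic carbinol centre is removed in step 4.

Step 4
Reactants: 7 rac-diaryl carbinol
Product: 8 [4-bromo-2-methoxy-6-(4-methoxybenzyloxy)phenyl](3,5-dimethoxyphenyl)methanone
Conditions: Dess–Martin periodinane, CH2Cl2, 23 °C
Reagents that add atoms: none
Why: Dess–Martin oxidation of a diaryl carbinol to the benzophenone; PMB ether and aryl bromide are inert.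

Step 5
Reactants: 8 diaryl ketone
Product: 9 hydrazone of 8 (E/Z mixture)
Conditions: N2H4·H2O (20 equiv), AcOH (cat.), EtOH, 100 °C, sealed tube
Reagents that add atoms: hydrazine, NN
Why: Hydrazone condensation; the 2,6-disubstituted benzophenone needs forcing conditions, and nothing else in 8 is electrophilic toward hydrazine.

Step 6
Reactants: 9 hydrazone
Product: 11 (2R,3S)-6-bromo-3-(3,5-dimethoxyphenyl)-4-methoxy-2-(4-methoxyphenyl)-2,3-dihydro-1-benzofuran (cis), via diazo compound 10 (not isolated)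
Conditions: MnO2, CH2Cl2, 0 °C, filter; then Rh2(PTAD)4 (1 mol %, whichever enantiomer leads to the 3S product), CH2Cl2, 0 → 23 °C
Reagents that add atoms: none
Why: Hydrazone oxidation to the diaryldiazomethane, then enantioselective intramolecular Rh-carbene 1,5 C–H insertion into the activated OCH2Ar bond; the chiral carboxylate catalyst sets C3 (S) and gives the cis isomer (C2 R).

Step 7
Reactants: 11 cis-dihydrobenzofuran
Product: 12 (2S,3S)-6-bromo-3-(3,5-dimethoxyphenyl)-4-methoxy-2-(4-methoxyphenyl)-2,3-dihydro-1-benzofuran (trans; G–Br)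
Conditions: CF3CO2H, CH2Cl2, 0 → 23 °C
Reagents that add atoms: none
Why: Acid-mediated epimerisation: reversible C2–O ionisation to the 4-methoxybenzylic cation and reclosure gives the more stable trans isomer (C2 becomes S) while C3 is untouched.

Step 8
Reactants: 13 3,5-dimethoxybenzyl alcohol
Product: 14 2-bromo-3,5-dimethoxybenzyl alcohol
Conditions: NBS, MeCN, 0 → 23 °C
Reagents that add atoms: N-bromosuccinimide, BrN1C(=O)CCC1=O
Why: Electrophilic aromatic bromination para to one methoxy group and ortho to the side chain, avoiding the hindered position between the two methoxy groups.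

Step 9
Reactants: 14 2-bromo-3,5-dimethoxybenzyl alcohol
Product: 17 5,7-dimethoxy-2-benzofuran-1(3H)-one (5,7-dimethoxyphthalide), via dilithio species 15 (not isolated), via hydroxy acid 16 (not isolated)
Conditions: n-BuLi (2.2 equiv), THF, −78 °C; CO2, −78 → 23 °C; then 2 M HCl, 23 °C
Reagents that add atoms: carbon dioxide, O=C=O
Why: Bromine–lithium exchange on the lithium alkoxide, carboxylation, and acid lactonisation of the ortho-hydroxymethyl benzoic acid.

Step 10
Reactants: 17 5,7-dimethoxyphthalide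
Product: 18 7-hydroxy-5-methoxy-2-benzofuran-1(3H)-one
Conditions: BCl3 (1.2 equiv), CH2Cl2, −78 → 0 °C; then H2O
Reagents that add atoms: none
Why: Chelation-controlled Lewis acid demethylation cleaves only the methoxy group next to the lactone carbonyl.

Step 11
Reactants: 18 7-hydroxy-5-methoxyphthalide; 19 4-methoxybenzyl chloride
Product: 20 5-methoxy-7-(4-methoxybenzyloxy)-2-benzofuran-1(3H)-one
Conditions: K2CO3, DMF, 60 °C
Reagents that add atoms: none
Why: Williamson etherification of the phenol installs the benzylic ether that later becomes C2 and its aryl group in dihydrobenzofuran 2.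

Step 12
Reactants: 12 G–Br; 20 5-methoxy-7-(4-methoxybenzyloxy)phthalide
Product: 22 keto alcohol G–C(=O)–[2-(hydroxymethyl)-4-methoxy-6-(4-methoxybenzyloxy)phenyl], via aryllithium 21 (not isolated)
Conditions: n-BuLi (1.05 equiv), THF, −78 °C; then 20, −78 °C; then H2O
Reagents that add atoms: none
Why: Bromine–lithium exchange and single acyl addition to the lactone; the tetrahedral lactolate is stable at −78 °C, so it gives the diaryl ketone (in equilibrium with its lactol) without double addition.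

Step 13
Reactants: 22 keto alcohol
Product: 23 G–C(=O)–[4-methoxy-6-(4-methoxybenzyloxy)-2-(triisopropylsilyloxymethyl)phenyl]
Conditions: TIPSCl, imidazole, DMF, 23 °C
Reagents that add atoms: chlorotriisopropylsilane, CC(C)[Si](Cl)(C(C)C)C(C)C
Why: Silylation traps the open keto form and removes the O–H that would capture the carbene; a benzylic CH2OSi has no C–H in the 1,5-position.

Step 14
Reactants: 23 silyl-protected diaryl ketone
Product: 24 hydrazone of 23 (E/Z mixture)
Conditions: N2H4·H2O (20 equiv), AcOH (cat.), n-BuOH, 110 °C, sealed tube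
Reagents that add atoms: hydrazine, NN
Why: Hydrazone condensation on a ketone hindered on one side only; silyl and PMB ethers, aryl methyl ethers and dihydrobenzofuran 1 tolerate hydrazine.

Step 15
Reactants: 24 hydrazone
Product: 26 (2R,3S)-3-G-6-methoxy-2-(4-methoxyphenyl)-4-(triisopropylsilyloxymethyl)-2,3-dihydro-1-benzofuran (cis), via diazo compound 25 (not isolated)
Conditions: MnO2, CH2Cl2, 0 °C, filter; then Rh2(PTAD)4 (1 mol %, whichever enantiomer leads to the 3S product), CH2Cl2, 0 → 23 °C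
Reagents that add atoms: none
Why: Second enantioselective Rh-carbene C–H insertion into the OCH2Ar bond; the catalyst sets C3 (S) of dihydrobenzofuran 2 independently of the remote unit G and gives the cis isomer (C2 R).

Step 16
Reactants: 26 cis-dihydrobenzofuran
Product: 27 (2S,3S)-3-G-6-methoxy-2-(4-methoxyphenyl)-4-(triisopropylsilyloxymethyl)-2,3-dihydro-1-benzofuran (trans)
Conditions: CF3CO2H, CH2Cl2, 0 → 23 °C
Reagents that add atoms: none
Why: Acid-mediated epimerisation at C2 through the 4-methoxybenzylic cation gives the trans isomer (C2 S); the bulky silyl ether oxygen does not compete with the phenol for the cation, and the already trans unit G is unchanged.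

Step 17
Reactants: 27 trans silyl ether
Product: 28 [(2S,3S)-3-G-6-methoxy-2-(4-methoxyphenyl)-2,3-dihydro-1-benzofuran-4-yl]methanol
Conditions: TBAF, THF, 0 → 23 °C
Reagents that add atoms: none
Why: Fluoride desilylation under non-acidic conditions leaves both dihydrobenzofurans untouched.

Step 18
Reactants: 28 benzylic alcohol
Product: 29 (2S,3S)-4-(chloromethyl)-3-G-6-methoxy-2-(4-methoxyphenyl)-2,3-dihydro-1-benzofuran
Conditions: PPh3, NCS, THF, 0 → 23 °C (phosphonium salt preformed)
Reagents that add atoms: N-chlorosuccinimide, ClN1C(=O)CCC1=O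
Why: Appel-type chlorination of a primary benzylic alcohol under neutral conditions; the meta-alkoxy benzylic chloride is not prone to ionisation.

Step 19
Reactants: 29 benzylic chloride
Product: 30 methyl 2-[(2S,3S)-3-G-6-methoxy-2-(4-methoxyphenyl)-2,3-dihydro-1-benzofuran-4-yl]acetate
Conditions: Pd(PPh3)2Cl2 (5 mol %), CO (1 atm), i-Pr2NEt, MeOH/THF, 60 °C
Reagents that add atoms: carbon monoxide, [C-]#[O+]; methanol, CO
Why: Palladium-catalysed alkoxycarbonylation of a benzyl chloride gives the arylacetate; the ester is introduced only now because it would cyclise onto the hydrazone of step 14.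

Step 20
Reactants: 30 methyl arylacetate; 31 methyl 2,4-dimethoxybenzoate
Product: 33 methyl 3-(2,4-dimethoxyphenyl)-3-oxo-2-[(2S,3S)-3-G-6-methoxy-2-(4-methoxyphenyl)-2,3-dihydro-1-benzofuran-4-yl]propanoate (both C2 epimers), via lithium enolate 32 (not isolated)
Conditions: LiHMDS (2.5 equiv), THF, −78 °C; then 31 (3 equiv), −78 → 40 °C; then 1 M HCl
Reagents that add atoms: none
Why: Crossed Claisen condensation: the arylacetate is fully enolised first, so the only ester electrophile is the non-enolisable benzoate, and deprotonation of the β-keto ester drives it; the triarylmethine C–H bonds are not acidic enough for LiHMDS, and the new centre is lost in step 21.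

Step 21
Reactants: 33 β-keto ester
Product: 34 1-(2,4-dimethoxyphenyl)-2-[(2S,3S)-3-G-6-methoxy-2-(4-methoxyphenyl)-2,3-dihydro-1-benzofuran-4-yl]ethanone
Conditions: LiCl, DMSO/H2O, 130 °C
Reagents that add atoms: none
Why: Krapcho dealkoxycarbonylation of an α-aryl β-keto ester under neutral conditions avoids the retro-Claisen cleavage that hydroxide would cause.

Step 22
Reactants: 34 deoxybenzoin
Product: 35 1-(2,4-dimethoxyphenyl)-2-[(2S,3S)-3-G-6-methoxy-2-(4-methoxyphenyl)-2,3-dihydro-1-benzofuran-4-yl]ethanol (both carbinol epimers)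
Conditions: NaBH4, MeOH/THF, 0 °C
Reagents that add atoms: none
Why: Borohydride reduction of the aryl ketone; the carbinol configuration is irrelevant because the centre is ionised in step 23.

Step 23
Reactants: 35 benzylic carbinol
Product: 36 octa-O-methyl ether of the target (all five stereocentres S)
Conditions: CF3CO2H, CH2Cl2 (0.005 M), 0 → 23 °C
Reagents that add atoms: none
Why: Intramolecular Friedel–Crafts alkylation: the 2,4-dimethoxybenzylic cation is attacked by the ring A carbon ortho to the furan oxygen (the other ortho carbon is shielded by the methoxy group forced toward it), and closure through the conformer with the aryl group pseudo-equatorial and anti to C2 of dihydrobenzofuran 2 is expected to set the new centre S, as in acid cyclisations of ε-viniferin-type stilbenes to ampelopsin B-type cores.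

Step 24
Reactants: 36 octamethyl ether
Product: 37 target CNP0154774.1
Conditions: BBr3 (24 equiv), CH2Cl2, −78 → 23 °C; then H2O
Reagents that add atoms: none
Why: Lewis acid cleavage of the eight aryl methyl ethers; no stereocentre bears a leaving group other than the furan oxygens, whose trans arrangement is the thermodynamic one even if they open reversibly.

**Compound list**
1 | 4-bromo-2,6-difluorobenzaldehyde | O=Cc1c(F)cc(Br)cc1F | starting material
2 | 4-methoxybenzyl alcohol | COc1ccc(CO)cc1 | starting material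
3 | 4-bromo-2-fluoro-6-(4-methoxybenzyloxy)benzaldehyde | O=Cc1c(F)cc(Br)cc1OCc1ccc(OC)cc1 | intermediate
4 | 4-bromo-2-methoxy-6-(4-methoxybenzyloxy)benzaldehyde | O=Cc1c(OC)cc(Br)cc1OCc1ccc(OC)cc1 | intermediate
5 | 1-bromo-3,5-dimethoxybenzene | COc1cc(Br)cc(OC)c1 | starting material
6 | 3,5-dimethoxyphenylmagnesium bromide | COc1cc([Mg]Br)cc(OC)c1 | intermediate
7 | rac-[4-bromo-2-methoxy-6-(4-methoxybenzyloxy)phenyl](3,5-dimethoxyphenyl)methanol | OC(c1cc(OC)cc(OC)c1)c1c(OC)cc(Br)cc1OCc1ccc(OC)cc1 | intermediate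
8 | [4-bromo-2-methoxy-6-(4-methoxybenzyloxy)phenyl](3,5-dimethoxyphenyl)methanone | O=C(c1cc(OC)cc(OC)c1)c1c(OC)cc(Br)cc1OCc1ccc(OC)cc1 | intermediate
9 | hydrazone of 8 | NN=C(c1cc(OC)cc(OC)c1)c1c(OC)cc(Br)cc1OCc1ccc(OC)cc1 | intermediate
10 | diazo compound from 9 | [N-]=[N+]=C(c1cc(OC)cc(OC)c1)c1c(OC)cc(Br)cc1OCc1ccc(OC)cc1 | intermediate
11 | (2R,3S)-6-bromo-3-(3,5-dimethoxyphenyl)-4-methoxy-2-(4-methoxyphenyl)-2,3-dihydro-1-benzofuran (cis) | COc1ccc([C@@H]2Oc3cc(Br)cc(OC)c3[C@@H]2c2cc(OC)cc(OC)c2)cc1 | intermediate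
12 | (2S,3S)-6-bromo-3-(3,5-dimethoxyphenyl)-4-methoxy-2-(4-methoxyphenyl)-2,3-dihydro-1-benzofuran (trans; G–Br) | COc1ccc([C@H]2Oc3cc(Br)cc(OC)c3[C@@H]2c2cc(OC)cc(OC)c2)cc1 | intermediate
13 | 3,5-dimethoxybenzyl alcohol | COc1cc(CO)cc(OC)c1 | starting material
14 | 2-bromo-3,5-dimethoxybenzyl alcohol | COc1cc(CO)c(Br)c(OC)c1 | intermediate
15 | lithium (2-lithio-3,5-dimethoxyphenyl)methanolate | COc1cc(CO[Li])c([Li])c(OC)c1 | intermediate
16 | 2-(hydroxymethyl)-4,6-dimethoxybenzoic acid | COc1cc(CO)c(C(=O)O)c(OC)c1 | intermediate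
17 | 5,7-dimethoxy-2-benzofuran-1(3H)-one | COc1cc2c(c(OC)c1)C(=O)OC2 | intermediate
18 | 7-hydroxy-5-methoxy-2-benzofuran-1(3H)-one | COc1cc2c(c(O)c1)C(=O)OC2 | intermediate
19 | 4-methoxybenzyl chloride | COc1ccc(CCl)cc1 | starting material
20 | 5-methoxy-7-(4-methoxybenzyloxy)-2-benzofuran-1(3H)-one | COc1ccc(COc2cc(OC)cc3c2C(=O)OC3)cc1 | intermediate
21 | aryllithium G–Li | COc1ccc([C@H]2Oc3cc([Li])cc(OC)c3[C@@H]2c2cc(OC)cc(OC)c2)cc1 | intermediate
22 | G–C(=O)–[2-(hydroxymethyl)-4-methoxy-6-(4-methoxybenzyloxy)phenyl] | COc1ccc([C@H]2Oc3cc(cc(OC)c3[C@@H]2c2cc(OC)cc(OC)c2)C(=O)c2c(CO)cc(OC)cc2OCc2ccc(OC)cc2)cc1 | intermediate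
23 | G–C(=O)–[4-methoxy-6-(4-methoxybenzyloxy)-2-(triisopropylsilyloxymethyl)phenyl] | COc1ccc([C@H]2Oc3cc(cc(OC)c3[C@@H]2c2cc(OC)cc(OC)c2)C(=O)c2c(CO[Si](C(C)C)(C(C)C)C(C)C)cc(OC)cc2OCc2ccc(OC)cc2)cc1 | intermediate
24 | hydrazone of 23 | COc1ccc([C@H]2Oc3cc(cc(OC)c3[C@@H]2c2cc(OC)cc(OC)c2)C(=NN)c2c(CO[Si](C(C)C)(C(C)C)C(C)C)cc(OC)cc2OCc2ccc(OC)cc2)cc1 | intermediate
25 | diazo compound from 24 | COc1ccc([C@H]2Oc3cc(cc(OC)c3[C@@H]2c2cc(OC)cc(OC)c2)C(=[N+]=[N-])c2c(CO[Si](C(C)C)(C(C)C)C(C)C)cc(OC)cc2OCc2ccc(OC)cc2)cc1 | intermediate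
26 | (2R,3S)-3-G-6-methoxy-2-(4-methoxyphenyl)-4-(triisopropylsilyloxymethyl)-2,3-dihydro-1-benzofuran (cis) | COc1ccc([C@H]2Oc3cc(cc(OC)c3[C@@H]2c2cc(OC)cc(OC)c2)[C@H]2c3c(cc(OC)cc3O[C@H]2c2ccc(OC)cc2)CO[Si](C(C)C)(C(C)C)C(C)C)cc1 | intermediate
27 | (2S,3S)-3-G-6-methoxy-2-(4-methoxyphenyl)-4-(triisopropylsilyloxymethyl)-2,3-dihydro-1-benzofuran (trans) | COc1ccc([C@H]2Oc3cc(cc(OC)c3[C@@H]2c2cc(OC)cc(OC)c2)[C@H]2c3c(cc(OC)cc3O[C@@H]2c2ccc(OC)cc2)CO[Si](C(C)C)(C(C)C)C(C)C)cc1 | intermediate
28 | [(2S,3S)-3-G-6-methoxy-2-(4-methoxyphenyl)-2,3-dihydro-1-benzofuran-4-yl]methanol | COc1ccc([C@H]2Oc3cc(cc(OC)c3[C@@H]2c2cc(OC)cc(OC)c2)[C@H]2c3c(cc(OC)cc3O[C@@H]2c2ccc(OC)cc2)CO)cc1 | intermediate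
29 | (2S,3S)-4-(chloromethyl)-3-G-6-methoxy-2-(4-methoxyphenyl)-2,3-dihydro-1-benzofuran | COc1ccc([C@H]2Oc3cc(cc(OC)c3[C@@H]2c2cc(OC)cc(OC)c2)[C@H]2c3c(cc(OC)cc3O[C@@H]2c2ccc(OC)cc2)CCl)cc1 | intermediate
30 | methyl 2-[(2S,3S)-3-G-6-methoxy-2-(4-methoxyphenyl)-2,3-dihydro-1-benzofuran-4-yl]acetate | COc1ccc([C@H]2Oc3cc(cc(OC)c3[C@@H]2c2cc(OC)cc(OC)c2)[C@H]2c3c(cc(OC)cc3O[C@@H]2c2ccc(OC)cc2)CC(=O)OC)cc1 | intermediate
31 | methyl 2,4-dimethoxybenzoate | COC(=O)c1ccc(OC)cc1OC | starting material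
32 | lithium enolate of 30 | COc1ccc([C@H]2Oc3cc(cc(OC)c3[C@@H]2c2cc(OC)cc(OC)c2)[C@H]2c3c(cc(OC)cc3O[C@@H]2c2ccc(OC)cc2)C=C(OC)O[Li])cc1 | intermediate
33 | methyl 3-(2,4-dimethoxyphenyl)-3-oxo-2-[(2S,3S)-3-G-6-methoxy-2-(4-methoxyphenyl)-2,3-dihydro-1-benzofuran-4-yl]propanoate (C2 epimers) | COc1ccc([C@H]2Oc3cc(cc(OC)c3[C@@H]2c2cc(OC)cc(OC)c2)[C@H]2c3c(cc(OC)cc3O[C@@H]2c2ccc(OC)cc2)C(C(=O)OC)C(=O)c2ccc(OC)cc2OC)cc1 | intermediate
34 | 1-(2,4-dimethoxyphenyl)-2-[(2S,3S)-3-G-6-methoxy-2-(4-methoxyphenyl)-2,3-dihydro-1-benzofuran-4-yl]ethanone | COc1ccc([C@H]2Oc3cc(cc(OC)c3[C@@H]2c2cc(OC)cc(OC)c2)[C@H]2c3c(cc(OC)cc3O[C@@H]2c2ccc(OC)cc2)CC(=O)c2ccc(OC)cc2OC)cc1 | intermediate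
35 | 1-(2,4-dimethoxyphenyl)-2-[(2S,3S)-3-G-6-methoxy-2-(4-methoxyphenyl)-2,3-dihydro-1-benzofuran-4-yl]ethanol (carbinol epimers) | COc1ccc([C@H]2Oc3cc(cc(OC)c3[C@@H]2c2cc(OC)cc(OC)c2)[C@H]2c3c(cc(OC)cc3O[C@@H]2c2ccc(OC)cc2)CC(O)c2ccc(OC)cc2OC)cc1 | intermediate
36 | octa-O-methyl ether of the target (two trans-2,3-diaryl dihydrobenzofurans fused to a 10,11-dihydro-5H-dibenzo[a,d]cycloheptene; all five stereocentres S) | COc1ccc([C@H]2Oc3c4c(cc(OC)c3[C@@H]2c2cc(OC)cc(OC)c2)[C@H]2c3c(cc(OC)cc3O[C@@H]2c2ccc(OC)cc2)C[C@H]4c2ccc(OC)cc2OC)cc1 | intermediate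
37 | CNP0154774.1 (octaphenol; all five stereocentres S) | Oc1ccc([C@H]2Oc3c4c(cc(O)c3[C@@H]2c2cc(O)cc(O)c2)[C@H]2c3c(cc(O)cc3O[C@@H]2c2ccc(O)cc2)C[C@H]4c2ccc(O)cc2O)cc1 | target

**Step count**
Total steps: 24. Longest linear sequence: 20 (steps 1–7, then 12–24).

**Three steps most likely to fail**

Step 15 (with its hydrazone, step 14): the ketone is hindered on one side, and the carbene must insert with catalyst control next to a bulky neighbour. The fallback sets out from 23 and comes back at 27. Ketone 23 is treated with LiTMP in THF at −78 → 0 °C, so that the benzylic ether carbanion adds to the neighbouring carbonyl (intramolecular aldol-type addition) and gives the tertiary 3-hydroxy-2,3-dihydrobenzofuran F1 as an isomer mixture. Et3SiH/CF3CO2H in CH2Cl2 at 0 °C then ionises the carbinol, delivers hydride and equilibrates C2 to trans. Because unit G is already a single enantiomer, the two trans products are diastereomers; 27 is separated from its isomer by chromatography, at the cost of about half the material.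

Step 20: the enolate is hindered and the benzoate is electron-rich, so the condensation may stall. The fallback sets out from 29 and comes back at 34. Chloride 29 is displaced with PhSO2Na in DMF to give the benzyl phenyl sulfone F2. Its anion (n-BuLi, 2.2 equiv, THF, −78 °C) is acylated with benzoate 31 to give the β-keto sulfone F3. Reductive desulfonylation with Zn dust in AcOH/THF then gives deoxybenzoin 34.

Step 23: regiochemistry on ring A and the configuration of the new benzylic centre rest on substrate control, and the cation can also eliminate or oligomerise. The fallback sets out from 34 and comes back at 36. Ketone 34 is cyclodehydrated with MeSO3H in CH2Cl2 (intramolecular Friedel–Crafts hydroxyalkylation, then loss of water) to give the conjugated cycloheptene F4. Ionic hydrogenation with Et3SiH/CF3CO2H then sets the benzylic centre by hydride delivery to the ring cation from the less hindered face, giving 36; the stereo-determining event is thus C–H rather than C–C bond formation.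

**Further compounds**
F1 | step 15 | 3-G-3-hydroxy-6-methoxy-2-(4-methoxyphenyl)-4-(triisopropylsilyloxymethyl)-2,3-dihydro-1-benzofuran (isomer mixture at C2 and C3) | COc1ccc([C@H]2Oc3cc(cc(OC)c3[C@@H]2c2cc(OC)cc(OC)c2)C2(O)c3c(cc(OC)cc3OC2c2ccc(OC)cc2)CO[Si](C(C)C)(C(C)C)C(C)C)cc1
F2 | step 20 | (2S,3S)-3-G-6-methoxy-2-(4-methoxyphenyl)-4-(phenylsulfonylmethyl)-2,3-dihydro-1-benzofuran | COc1ccc([C@H]2Oc3cc(cc(OC)c3[C@@H]2c2cc(OC)cc(OC)c2)[C@H]2c3c(cc(OC)cc3O[C@@H]2c2ccc(OC)cc2)CS(=O)(=O)c2ccccc2)cc1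
F3 | step 20 | 1-(2,4-dimethoxyphenyl)-2-(phenylsulfonyl)-2-[(2S,3S)-3-G-6-methoxy-2-(4-methoxyphenyl)-2,3-dihydro-1-benzofuran-4-yl]ethanone | COc1ccc([C@H]2Oc3cc(cc(OC)c3[C@@H]2c2cc(OC)cc(OC)c2)[C@H]2c3c(cc(OC)cc3O[C@@H]2c2ccc(OC)cc2)C(S(=O)(=O)c2ccccc2)C(=O)c2ccc(OC)cc2OC)cc1
F4 | step 23 | cycloheptene analogue of 36 (C=C between the aryl-bearing carbon and the former CH2) | COc1ccc([C@H]2Oc3c4c(cc(OC)c3[C@@H]2c2cc(OC)cc(OC)c2)[C@H]2c3c(cc(OC)cc3O[C@@H]2c2ccc(OC)cc2)C=C4c2ccc(OC)cc2OC)cc1
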